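**Retrosynthetic overview**
1. Target 21 ← BBr3 cleavage of three aryl methyl ethers ← hydrogenation of macrocyclic stilbene 19.
2. 19 ← intramolecular Wittig between a ring D aldehyde and a ring A benzylic phosphonium salt (17); this closes the 17-membered macrocycle.
3. Open-chain tetra-aryl 13 ← hydrogenation and decarboxylation of acrylic acid 11 ← Perkin (aldol-type) condensation of arylacetic acid 6 (rings A–O–B) with aldehyde 9 (rings C–O–D); this is the key C–C bond of the ring B–ring C bridge.
4. 6 ← one-carbon homologation of aldehyde 3 ← SNAr of phenol 1 with 4-fluorobenzaldehyde; 9 ← SNAr of o-vanillin with 2-fluorobenzonitrile.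
5. Ring order: the four benzene rings are bought; the only ring formed is the macrocycle, last (step 12).

Assumption: the target has no stereocentre and no configurationally fixed axis or plane, so it is achiral and needs no stereocontrol.

Ring labels: ring A = trioxygenated ring (from 1); ring B = para-linked ring (from 2); ring C = 1,2,3-trisubstituted ring (from 7); ring D = ortho-linked ring (from 8).

**Route**

Step 1
Reactants: 1 methyl 3-hydroxy-4,5-dimethoxybenzoate; 2 4-fluorobenzaldehyde
Product: 3 methyl 3-(4-formylphenoxy)-4,5-dimethoxybenzoate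
Conditions: K2CO3, DMF, 120 °C
Reagents that add atoms: none
Why: SNAr (addition–elimination) in which the phenoxide of 1 displaces fluoride para to the activating formyl group of 2, the methyl ester being inert to K2CO3 in dry DMF.

Step 2
Reactants: 3 methyl 3-(4-formylphenoxy)-4,5-dimethoxybenzoate
Product: 4 methyl 3,4-dimethoxy-5-[4-(2-methoxyethenyl)phenoxy]benzoate (E/Z mixture; E drawn)
Conditions: MeOCH2PPh3Cl, KOtBu, THF, 0 °C to rt
Reagents that add atoms: (methoxymethyl)triphenylphosphonium chloride, COC[P+](c1ccccc1)(c1ccccc1)c1ccccc1.[Cl-]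
Why: Wittig olefination with the non-stabilised methoxymethylene ylide adds the one carbon needed for the arylacetic acid, the aldehyde reacting far faster than the aryl ester; the E/Z ratio is irrelevant because step 3 removes the double bond.

Step 3
Reactants: 4 methyl 3,4-dimethoxy-5-[4-(2-methoxyethenyl)phenoxy]benzoate
Product: 5 methyl 3,4-dimethoxy-5-[4-(2-oxoethyl)phenoxy]benzoate (used crude)
Conditions: 2 M HCl (aq), THF, 50 °C
Reagents that add atoms: water, O
Why: Acid-catalysed enol ether hydrolysis (C-protonation, water addition, loss of methanol) unmasks the arylacetaldehyde under conditions too mild to hydrolyse the methyl benzoate.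

Step 4
Reactants: 5 methyl 3,4-dimethoxy-5-[4-(2-oxoethyl)phenoxy]benzoate
Product: 6 {4-[2,3-dimethoxy-5-(methoxycarbonyl)phenoxy]phenyl}acetic acid
Conditions: NaClO2, NaH2PO4, 2-methyl-2-butene, tBuOH/H2O, rt
Reagents that add atoms: NaClO2 (sodium chlorite), [Na+].[O-]Cl=O
Why: Pinnick oxidation converts the enolisable aldehyde into the acid chemoselectively, with 2-methyl-2-butene trapping hypochlorous acid so the electron-rich rings are not chlorinated.

Step 5
Reactants: 7 2-hydroxy-3-methoxybenzaldehyde (o-vanillin); 8 2-fluorobenzonitrile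
Product: 9 2-(2-formyl-6-methoxyphenoxy)benzonitrile
Conditions: Cs2CO3, DMF, 110 °C
Reagents that add atoms: none
Why: SNAr in which the phenoxide of o-vanillin displaces fluoride ortho to the activating nitrile of 8, the caesium phenoxide in DMF offsetting the lower nucleophilicity of this hindered, formyl-conjugated phenol.

Step 6
Reactants: 6 {4-[2,3-dimethoxy-5-(methoxycarbonyl)phenoxy]phenyl}acetic acid; 9 2-(2-formyl-6-methoxyphenoxy)benzonitrile
Product: 11 (2E)-3-[2-(2-cyanophenoxy)-3-methoxyphenyl]-2-{4-[2,3-dimethoxy-5-(methoxycarbonyl)phenoxy]phenyl}prop-2-enoic acid (the two aryl groups cis), via mixed acetic anhydride 10 (not isolated)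
Conditions: Ac2O, Et3N, 120 °C; then H2O, 2 M HCl
Reagents that add atoms: none
Why: Perkin condensation, an intermolecular aldol condensation of the enolate of mixed anhydride 10 with the non-enolisable aldehyde 9 followed by acyl transfer and loss of acetic acid, gives the acid with the aryl groups cis; ester and nitrile are inert and the geometry is erased in step 8.

Step 7
Reactants: 11 (2E)-3-[2-(2-cyanophenoxy)-3-methoxyphenyl]-2-{4-[2,3-dimethoxy-5-(methoxycarbonyl)phenoxy]phenyl}prop-2-enoic acid
Product: 12 methyl 3-(4-{(Z)-2-[2-(2-cyanophenoxy)-3-methoxyphenyl]ethenyl}phenoxy)-4,5-dimethoxybenzoate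
Conditions: Cu powder (cat.), quinoline, 220 °C, N2
Reagents that add atoms: none
Why: Copper-mediated protodecarboxylation of the alpha-aryl cinnamic acid proceeds with retention to the (Z)-stilbene; aryl ethers, the methyl ester and the nitrile tolerate hot quinoline, and any E isomer is equally useful.

Step 8
Reactants: 12 methyl 3-(4-{(Z)-2-[2-(2-cyanophenoxy)-3-methoxyphenyl]ethenyl}phenoxy)-4,5-dimethoxybenzoate
Product: 13 methyl 3-(4-{2-[2-(2-cyanophenoxy)-3-methoxyphenyl]ethyl}phenoxy)-4,5-dimethoxybenzoate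
Conditions: H2 (1 atm), 10% Pd/C, EtOAc, rt, stopped after 1 equiv H2
Reagents that add atoms: none
Why: Heterogeneous catalytic hydrogenation of the disubstituted stilbene C=C is much faster than reduction of the aryl nitrile or ester at 1 atm in a neutral solvent, and gives the flexible bibenzyl needed for ring closure.

Step 9
Reactants: 13 methyl 3-(4-{2-[2-(2-cyanophenoxy)-3-methoxyphenyl]ethyl}phenoxy)-4,5-dimethoxybenzoate
Product: 15 2-[2-(2-{4-[5-(hydroxymethyl)-2,3-dimethoxyphenoxy]phenyl}ethyl)-6-methoxyphenoxy]benzaldehyde, via aldimine 14 (not isolated)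
Conditions: iBu2AlH (4 equiv), CH2Cl2, −78 to 0 °C; then 1 M HCl, rt
Reagents that add atoms: water, O
Why: Hydride reduction with iBu2AlH takes the ester to the benzylic alcohol but stops at the N-aluminio imine for the nitrile, which aqueous acid hydrolyses through aldimine 14 to the aldehyde, so the two chain ends are differentiated in one operation.

Step 10
Reactants: 15 2-[2-(2-{4-[5-(hydroxymethyl)-2,3-dimethoxyphenoxy]phenyl}ethyl)-6-methoxyphenoxy]benzaldehyde
Product: 16 2-[2-(2-{4-[5-(bromomethyl)-2,3-dimethoxyphenoxy]phenyl}ethyl)-6-methoxyphenoxy]benzaldehyde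
Conditions: PBr3, CH2Cl2, 0 °C
Reagents that add atoms: phosphorus tribromide, BrP(Br)Br
Why: Bromination of the benzylic alcohol with PBr3 (SN2 displacement of the bromophosphite) is fast at 0 °C and leaves the aryl aldehyde untouched.

Step 11
Reactants: 16 2-[2-(2-{4-[5-(bromomethyl)-2,3-dimethoxyphenoxy]phenyl}ethyl)-6-methoxyphenoxy]benzaldehyde
Product: 17 {3-[4-(2-{2-(2-formylphenoxy)-3-methoxyphenyl}ethyl)phenoxy]-4,5-dimethoxybenzyl}triphenylphosphonium bromide
Conditions: PPh3, toluene, 100 °C
Reagents that add atoms: triphenylphosphine, c1ccc(cc1)P(c1ccccc1)c1ccccc1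
Why: SN2 quaternisation of PPh3 by the benzylic bromide gives the salt, which coexists with the aldehyde as long as no base is present.

Step 12
Reactants: 17 {3-[4-(2-{2-(2-formylphenoxy)-3-methoxyphenyl}ethyl)phenoxy]-4,5-dimethoxybenzyl}triphenylphosphonium bromide
Product: 19 macrocyclic stilbene (compound 20 with CH=CH in place of the CH2CH2 bridge between ring D and ring A; Z drawn; E/Z mixture carried on), via phosphonium ylide 18 (not isolated)
Conditions: NaOMe, CH2Cl2, rt, 17 added by syringe pump over 12 h (final about 1 mM)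
Reagents that add atoms: none
Why: Intramolecular Wittig olefination under high dilution, in which the semi-stabilised benzylic ylide condenses with the ring D aldehyde at the other chain end, closes the 17-membered ring; the alkene geometry is erased in step 13.

Step 13
Reactants: 19 macrocyclic stilbene
Product: 20 tri-O-methyl ether of the target (OMe at both ring A hydroxyl positions and at the ring C hydroxyl position)
Conditions: H2 (1 atm), 10% Pd/C, EtOAc, rt
Reagents that add atoms: none
Why: Catalytic hydrogenation saturates the stilbene bridge while diaryl ethers and aryl methyl ethers are inert.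

Step 14
Reactants: 20 tri-O-methyl ether of the target
Product: 21 target CNP0290892.0
Conditions: BBr3, CH2Cl2, −78 °C to rt; then H2O
Reagents that add atoms: none
Why: Lewis-acid ether cleavage in which BBr3 coordinates each methoxy oxygen and bromide removes the methyl group by SN2, whereas the diaryl ether C–O bonds cannot react this way; the product has no stereocentre.

**Compound list**
1 | methyl 3-hydroxy-4,5-dimethoxybenzoate | COC(=O)c1cc(O)c(OC)c(OC)c1 | starting material
2 | 4-fluorobenzaldehyde | O=Cc1ccc(F)cc1 | starting material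
3 | methyl 3-(4-formylphenoxy)-4,5-dimethoxybenzoate | COC(=O)c1cc(Oc2ccc(C=O)cc2)c(OC)c(OC)c1 | intermediate
4 | methyl 3,4-dimethoxy-5-[4-(2-methoxyethenyl)phenoxy]benzoate (E/Z mixture, E drawn) | COC(=O)c1cc(Oc2ccc(/C=C/OC)cc2)c(OC)c(OC)c1 | intermediate
5 | methyl 3,4-dimethoxy-5-[4-(2-oxoethyl)phenoxy]benzoate | COC(=O)c1cc(Oc2ccc(CC=O)cc2)c(OC)c(OC)c1 | intermediate
6 | {4-[2,3-dimethoxy-5-(methoxycarbonyl)phenoxy]phenyl}acetic acid | COC(=O)c1cc(Oc2ccc(CC(=O)O)cc2)c(OC)c(OC)c1 | intermediate
7 | 2-hydroxy-3-methoxybenzaldehyde (o-vanillin) | COc1cccc(C=O)c1O | starting material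
8 | 2-fluorobenzonitrile | N#Cc1ccccc1F | starting material
9 | 2-(2-formyl-6-methoxyphenoxy)benzonitrile | COc1cccc(C=O)c1Oc1ccccc1C#N | intermediate
10 | mixed anhydride of acid 6 with acetic acid (not isolated) | COC(=O)c1cc(Oc2ccc(CC(=O)OC(C)=O)cc2)c(OC)c(OC)c1 | intermediate
11 | (2E)-3-[2-(2-cyanophenoxy)-3-methoxyphenyl]-2-{4-[2,3-dimethoxy-5-(methoxycarbonyl)phenoxy]phenyl}prop-2-enoic acid | COC(=O)c1cc(Oc2ccc(cc2)/C(C(=O)O)=C\c2cccc(OC)c2Oc2ccccc2C#N)c(OC)c(OC)c1 | intermediate
12 | methyl 3-(4-{(Z)-2-[2-(2-cyanophenoxy)-3-methoxyphenyl]ethenyl}phenoxy)-4,5-dimethoxybenzoate | COC(=O)c1cc(Oc2ccc(cc2)/C=C\c2cccc(OC)c2Oc2ccccc2C#N)c(OC)c(OC)c1 | intermediate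
13 | methyl 3-(4-{2-[2-(2-cyanophenoxy)-3-methoxyphenyl]ethyl}phenoxy)-4,5-dimethoxybenzoate | COC(=O)c1cc(Oc2ccc(CCc3cccc(OC)c3Oc3ccccc3C#N)cc2)c(OC)c(OC)c1 | intermediate
14 | [3-(4-{2-[2-(2-(iminomethyl)phenoxy)-3-methoxyphenyl]ethyl}phenoxy)-4,5-dimethoxyphenyl]methanol (aldimine, not isolated) | OCc1cc(Oc2ccc(CCc3cccc(OC)c3Oc3ccccc3C=N)cc2)c(OC)c(OC)c1 | intermediate
15 | 2-[2-(2-{4-[5-(hydroxymethyl)-2,3-dimethoxyphenoxy]phenyl}ethyl)-6-methoxyphenoxy]benzaldehyde | OCc1cc(Oc2ccc(CCc3cccc(OC)c3Oc3ccccc3C=O)cc2)c(OC)c(OC)c1 | intermediate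
16 | 2-[2-(2-{4-[5-(bromomethyl)-2,3-dimethoxyphenoxy]phenyl}ethyl)-6-methoxyphenoxy]benzaldehyde | BrCc1cc(Oc2ccc(CCc3cccc(OC)c3Oc3ccccc3C=O)cc2)c(OC)c(OC)c1 | intermediate
17 | {3-[4-(2-{2-(2-formylphenoxy)-3-methoxyphenyl}ethyl)phenoxy]-4,5-dimethoxybenzyl}triphenylphosphonium bromide | [Br-].COc1cc(C[P+](c2ccccc2)(c2ccccc2)c2ccccc2)cc(Oc2ccc(CCc3cccc(OC)c3Oc3ccccc3C=O)cc2)c1OC | intermediate
18 | benzylidene ylide derived from 17 (not isolated) | COc1cc(C=P(c2ccccc2)(c2ccccc2)c2ccccc2)cc(Oc2ccc(CCc3cccc(OC)c3Oc3ccccc3C=O)cc2)c1OC | intermediate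
19 | macrocyclic stilbene, tri-O-methyl, CH=CH between ring D and ring A (Z drawn; E/Z mixture) | C1c2ccc(cc2)Oc2cc(cc(OC)c2OC)/C=C\c2ccccc2Oc2c(OC)cccc2C1 | intermediate
20 | tri-O-methyl ether of the target | COc1cc2cc(c1OC)Oc1ccc(cc1)CCc1cccc(OC)c1Oc1ccccc1CC2 | intermediate
21 | CNP0290892.0 (achiral) | Oc1cc2cc(c1O)Oc1ccc(cc1)CCc1cccc(O)c1Oc1ccccc1CC2 | target

**Totals**
Total step count: 14.
Longest linear sequence: 13 steps (steps 1–4 and 6–14, from 1); the other branch is step 5.

**Three steps most likely to fail, each with a fallback**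

Step 12 (Wittig macrocyclisation; oligomers may compete). The fallback sets out from 15 and comes back at 19. Oxidation of the benzylic alcohol of 15 with MnO2 in CH2Cl2 gives 2-[2-(2-{4-[5-formyl-2,3-dimethoxyphenoxy]phenyl}ethyl)-6-methoxyphenoxy]benzaldehyde F5. Slow addition of this dialdehyde to low-valent titanium made from TiCl4 and Zn with pyridine in refluxing THF (McMurry coupling, high dilution) closes the same C=C bond and gives 19 as an E/Z mixture, which rejoins the route at step 13.

Step 7 (decarboxylation at 220 °C; ester, nitrile or yield may suffer). The fallback sets out from 11 and comes back at 13, bypassing 12 and step 8. Hydrogenation of 11 (H2, Pd/C, EtOAc) gives racemic 3-[2-(2-cyanophenoxy)-3-methoxyphenyl]-2-{4-[2,3-dimethoxy-5-(methoxycarbonyl)phenoxy]phenyl}propanoic acid F3. Coupling with N-hydroxypyridine-2-thione and DCC gives its racemic 2-thioxopyridin-1(2H)-yl ester (Barton ester) F4. Photolysis of that ester with tBuSH (Barton reductive radical decarboxylation, rt) replaces the carboxyl group by hydrogen through the benzylic radical and delivers 13 directly; the transient stereocentre disappears in this step.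

Step 5 (SNAr with a hindered, weakly nucleophilic phenoxide). The fallback sets out from 7 and comes back at 9. The formyl group of 7 is first masked with ethylene glycol and TsOH (toluene, Dean–Stark) as 2-(1,3-dioxolan-2-yl)-6-methoxyphenol F1, whose phenoxide is no longer deactivated by conjugation. SNAr with 8 (Cs2CO3, DMF, 110 °C) then gives 2-[2-(1,3-dioxolan-2-yl)-6-methoxyphenoxy]benzonitrile F2, and 1 M HCl in THF releases the aldehyde 9.

**Further compounds**
F1 | step 5 | 2-(1,3-dioxolan-2-yl)-6-methoxyphenol | COc1cccc(C2OCCO2)c1O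
F2 | step 5 | 2-[2-(1,3-dioxolan-2-yl)-6-methoxyphenoxy]benzonitrile | COc1cccc(C2OCCO2)c1Oc1ccccc1C#N
F3 | step 7 | 3-[2-(2-cyanophenoxy)-3-methoxyphenyl]-2-{4-[2,3-dimethoxy-5-(methoxycarbonyl)phenoxy]phenyl}propanoic acid (racemic) | COC(=O)c1cc(Oc2ccc(cc2)C(Cc2cccc(OC)c2Oc2ccccc2C#N)C(O)=O)c(OC)c(OC)c1
F4 | step 7 | 2-thioxopyridin-1(2H)-yl ester of F3 (Barton ester, racemic) | COC(=O)c1cc(Oc2ccc(cc2)C(Cc2cccc(OC)c2Oc2ccccc2C#N)C(=O)ON2C=CC=CC2=S)c(OC)c(OC)c1
F5 | step 12 | 2-[2-(2-{4-[5-formyl-2,3-dimethoxyphenoxy]phenyl}ethyl)-6-methoxyphenoxy]benzaldehyde | O=Cc1cc(Oc2ccc(CCc3cccc(OC)c3Oc3ccccc3C=O)cc2)c(OC)c(OC)c1
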